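**Assumption:** the target has no stereocentre (the 1,1-dimethylallyl carbon carries two methyls), so it is achiral and "single enantiomer" means the compound as drawn; there is no stereochemistry to set.

**Catalyst for step 2** (unchanged, not numbered): 2-(pentafluorophenyl)-6,7-dihydro-5H-pyrrolo[2,1-c][1,2,4]triazol-2-ium tetrafluoroborate, F[B-](F)(F)F.Fc1c(F)c(F)c(F)c(F)c1[n+]1cn2CCCc2n1

## Retrosynthetic overview

1. Target 11 ⇒ 7-O-prenyl ether 9 by aromatic Claisen rearrangement (O→C8, allyl inversion gives the 1,1-dimethylallyl group) ⇒ 2'-hydroxygenistein 7 + prenyl bromide 8.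
2. 7 ⇒ 3-hydroxyisoflavanone 5 by dehydration (C2=C3) and O-demethylation.
3. 5 ⇒ keto-aldehyde 3 by NHC-catalysed intramolecular crossed benzoin: the C4–C3 bond is made from the aldehyde carbon as an acyl anion (Breslow enaminol) and the ketone carbonyl.
4. 3 ⇒ salicylaldehyde 1 + phenacyl bromide 2 (Williamson ether).
5. Ring order: rings A and B are bought; the pyranone ring C is closed in step 2 by the C–C bond formation.

## Route

**Step 1**
Reactants: 1 2-hydroxy-4,6-dimethoxybenzaldehyde; 2 2-bromo-1-(2,4-dimethoxyphenyl)ethan-1-one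
Product: 3 2-[2-(2,4-dimethoxyphenyl)-2-oxoethoxy]-4,6-dimethoxybenzaldehyde
Conditions: K2CO3 (1.2 equiv), KI (5 mol %), acetone, rt, 12 h
Reagents that add atoms: none
Why: Williamson ether synthesis; the only free phenol displaces the α-bromo ketone quickly at room temperature, where the competing Rap–Stoermer aldol/dehydration to a 2-aroylbenzofuran is slow.

**Step 2**
Reactants: 3 2-[2-(2,4-dimethoxyphenyl)-2-oxoethoxy]-4,6-dimethoxybenzaldehyde
Product: 5 (±)-3-(2,4-dimethoxyphenyl)-3-hydroxy-5,7-dimethoxychroman-4-one, via Breslow enaminol 4 (not isolated)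
Conditions: triazolium precatalyst (15 mol %), Et3N (15 mol %), PhMe, 60 °C, Ar
Reagents that add atoms: none
Why: NHC-catalysed intramolecular crossed aldehyde–ketone benzoin reaction, in which the carbene turns the formyl carbon into the nucleophilic Breslow enaminol 4 that attacks the ketone carbonyl 6-exo to form C4–C3 and release the catalyst (an isomerisation with no by-product); the C3 carbinol centre forms racemic with the achiral catalyst and is erased in step 3.

**Step 3**
Reactants: 5 (±)-3-(2,4-dimethoxyphenyl)-3-hydroxy-5,7-dimethoxychroman-4-one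
Product: 7 3-(2,4-dihydroxyphenyl)-5,7-dihydroxy-4H-chromen-4-one (2'-hydroxygenistein), via tetramethoxyisoflavone 6 (not isolated)
Conditions: TsOH·H2O (10 mol %), PhMe, 110 °C; evaporate; BBr3 (10 equiv), CH2Cl2, −78 → 40 °C; H2O quench
Reagents that add atoms: none
Why: acid-catalysed E1 dehydration (the C3 cation is stabilised by the 2,4-dimethoxyphenyl ring and loses H-2 to give the conjugated chromone 6), then BBr3 Lewis-acid cleavage of all four aryl methyl ethers, with the boron aryloxides hydrolysed on quench.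

**Step 4**
Reactants: 7 3-(2,4-dihydroxyphenyl)-5,7-dihydroxy-4H-chromen-4-one; 8 1-bromo-3-methylbut-2-ene (prenyl bromide)
Product: 9 3-(2,4-dihydroxyphenyl)-5-hydroxy-7-[(3-methylbut-2-en-1-yl)oxy]-4H-chromen-4-one
Conditions: K2CO3 (1.0 equiv), 8 (1.05 equiv), acetone, rt → 40 °C
Reagents that add atoms: none
Why: chemoselective Williamson O-alkylation; the 7-OH is a vinylogous carboxylic acid (pKa about 7, against about 9.5–10 for 2'-/4'-OH and a chelated 5-OH), so one equivalent of weak base gives only the 7-phenoxide.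

**Step 5**
Reactants: 9 3-(2,4-dihydroxyphenyl)-5-hydroxy-7-[(3-methylbut-2-en-1-yl)oxy]-4H-chromen-4-one
Product: 11 3-(2,4-dihydroxyphenyl)-5,7-dihydroxy-8-(2-methylbut-3-en-2-yl)-4H-chromen-4-one (target), via ortho-dienone 10 (not isolated)
Conditions: PhNEt2, 190 °C, Ar, sealed tube, 1–2 h
Reagents that add atoms: none
Why: aromatic Claisen rearrangement ([3,3]-sigmatropic) of the aryl prenyl ether delivers the inverted 1,1-dimethylallyl group to C8, the ortho position favoured in 7-allyloxychromones, and dienone 10 tautomerises to the phenol; the para position C4a is blocked, so no Cope shift follows, and no stereocentre remains.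

## Compound list

1 | 2-hydroxy-4,6-dimethoxybenzaldehyde | COc1cc(O)c(C=O)c(OC)c1 | starting material
2 | 2-bromo-1-(2,4-dimethoxyphenyl)ethan-1-one | COc1ccc(C(=O)CBr)c(OC)c1 | starting material
3 | 2-[2-(2,4-dimethoxyphenyl)-2-oxoethoxy]-4,6-dimethoxybenzaldehyde | COc1cc(OC)c(C=O)c(OCC(=O)c2ccc(OC)cc2OC)c1 | intermediate
4 | Breslow enaminol (carbene adduct of 3 at the formyl carbon; alkene geometry not defined) | OC(=C1N(c2c(F)c(F)c(F)c(F)c2F)N=C2CCCN12)c1c(OC)cc(OC)cc1OCC(=O)c1ccc(OC)cc1OC | intermediate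
5 | (±)-3-(2,4-dimethoxyphenyl)-3-hydroxy-5,7-dimethoxychroman-4-one (racemic at C3) | COc1cc(OC)c2c(c1)OCC(O)(c1ccc(OC)cc1OC)C2=O | intermediate
6 | 3-(2,4-dimethoxyphenyl)-5,7-dimethoxy-4H-chromen-4-one | COc1cc(OC)c2c(c1)occ(-c1ccc(OC)cc1OC)c2=O | intermediate
7 | 3-(2,4-dihydroxyphenyl)-5,7-dihydroxy-4H-chromen-4-one (2'-hydroxygenistein) | Oc1cc(O)c2c(c1)occ(-c1ccc(O)cc1O)c2=O | intermediate
8 | 1-bromo-3-methylbut-2-ene (prenyl bromide) | CC(C)=CCBr | starting material
9 | 3-(2,4-dihydroxyphenyl)-5-hydroxy-7-[(3-methylbut-2-en-1-yl)oxy]-4H-chromen-4-one | CC(C)=CCOc1cc(O)c2c(c1)occ(-c1ccc(O)cc1O)c2=O | intermediate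
10 | 3-(2,4-dihydroxyphenyl)-5-hydroxy-8-(2-methylbut-3-en-2-yl)-8H-chromene-4,7-dione (ortho-dienone, racemic at C8) | C=CC(C)(C)C1C(=O)C=C(O)C2=C1OC=C(c1ccc(O)cc1O)C2=O | intermediate
11 | 3-(2,4-dihydroxyphenyl)-5,7-dihydroxy-8-(2-methylbut-3-en-2-yl)-4H-chromen-4-one | C=CC(C)(C)c1c(O)cc(O)c2c(=O)c(-c3ccc(O)cc3O)coc12 | target

## Count and risks

Total step count: 5. Longest linear sequence: 5 (1 or 2 → 11).

**Step 2 (benzoin ring closure).** The aldehyde is flanked by two ortho oxygen substituents and is electron-rich, so formation of the Breslow enaminol may be slow. The ketone is also deactivated, and base can divert 3 to the Rap–Stoermer benzofuran. The fallback uses a stoichiometric acyl anion equivalent instead. It sets out from 1 and comes back to the route at 6. Compound 1 is condensed with propane-1,3-dithiol (BF3·OEt2 cat., CH2Cl2) to give 2-(2-hydroxy-4,6-dimethoxyphenyl)-1,3-dithiane F1. F1 is dilithiated (n-BuLi 2.2 equiv, THF, −30 °C) and C-benzylated with 2,4-dimethoxybenzyl chloride (COc1ccc(CCl)c(OC)c1) to give 2-(2,4-dimethoxybenzyl)-2-(2-hydroxy-4,6-dimethoxyphenyl)-1,3-dithiane F2. The dithiane is removed (MeI, CaCO3, aq. MeCN) to give the deoxybenzoin 2-(2,4-dimethoxyphenyl)-1-(2-hydroxy-4,6-dimethoxyphenyl)ethan-1-one F3. Heating F3 with DMF dimethyl acetal (COC(OC)N(C)C, 95 °C) adds C2 and closes the pyranone to give 6, which enters step 3 at the BBr3 stage.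

**Step 4 (selective 7-O-prenylation).** Over-alkylation at 4'-OH or 2'-OH, or C-prenylation of the phloroglucinol ring, may lower the yield. The fallback differentiates the 7-OH by protection. It sets out from 7 and comes back at 9. Compound 7 is peracetylated (Ac2O, pyridine) to 4-(5,7-diacetoxy-4-oxo-4H-chromen-3-yl)-1,3-phenylene diacetate F4. The most labile 7-acetate is removed selectively (PhSH, imidazole, NMP, 0 °C) to give the 7-hydroxy 5,2',4'-triacetate F5. Mitsunobu etherification with 3-methylbut-2-en-1-ol (PPh3, DIAD, THF) gives the 7-O-prenyl 5,2',4'-triacetate F6. Methanolysis (K2CO3 cat., MeOH, rt) gives 9.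

**Step 5 (Claisen rearrangement).** Some C6 regioisomer may form. At 190 °C the free ortho-phenol of the product can also cyclise onto the alkene (2,3,3-trimethyldihydrofuran) or undergo abnormal Claisen rearrangement. The fallback is a trap-and-release sequence. It sets out from 9 and comes back at 11. Compound 9 is heated with Ac2O and NaOAc in PhNEt2 (185 °C), so the substrate is peracetylated in the flask and the newly formed 7-phenol is captured as it appears, giving the 5,7,2',4'-tetraacetate of the target F7. Mild methanolysis (K2CO3 cat., MeOH, 0 °C → rt) gives 11.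

## Further compounds

F1 | step 2 | 2-(2-hydroxy-4,6-dimethoxyphenyl)-1,3-dithiane | COc1cc(O)c(C2SCCCS2)c(OC)c1
F2 | step 2 | 2-(2,4-dimethoxybenzyl)-2-(2-hydroxy-4,6-dimethoxyphenyl)-1,3-dithiane | COc1ccc(CC2(c3c(O)cc(OC)cc3OC)SCCCS2)c(OC)c1
F3 | step 2 | 2-(2,4-dimethoxyphenyl)-1-(2-hydroxy-4,6-dimethoxyphenyl)ethan-1-one | COc1ccc(CC(=O)c2c(O)cc(OC)cc2OC)c(OC)c1
F4 | step 4 | 4-(5,7-diacetoxy-4-oxo-4H-chromen-3-yl)-1,3-phenylene diacetate | CC(=O)Oc1cc(OC(C)=O)c2c(c1)occ(-c1ccc(OC(C)=O)cc1OC(C)=O)c2=O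
F5 | step 4 | 4-(5-acetoxy-7-hydroxy-4-oxo-4H-chromen-3-yl)-1,3-phenylene diacetate | Oc1cc(OC(C)=O)c2c(c1)occ(-c1ccc(OC(C)=O)cc1OC(C)=O)c2=O
F6 | step 4 | 4-{5-acetoxy-7-[(3-methylbut-2-en-1-yl)oxy]-4-oxo-4H-chromen-3-yl}-1,3-phenylene diacetate | CC(C)=CCOc1cc(OC(C)=O)c2c(c1)occ(-c1ccc(OC(C)=O)cc1OC(C)=O)c2=O
F7 | step 5 | 4-[5,7-diacetoxy-8-(2-methylbut-3-en-2-yl)-4-oxo-4H-chromen-3-yl]-1,3-phenylene diacetate | C=CC(C)(C)c1c(OC(C)=O)cc(OC(C)=O)c2c(=O)c(-c3ccc(OC(C)=O)cc3OC(C)=O)coc12
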